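**Retrosynthetic overview**

1. Target 20, (3S,13Z)-1-(3,4-dihydroxyphenyl)-3-hydroxydocos-13-en-5-one, comes from its tris-TBS ether 19 by one global desilylation.
2. Key disconnection C9–C10: a plain CH2–CH2 bond with two primary carbons, C9 four carbons beyond the C5 ketone and C10 three carbons before the C13=C14 Z-alkene. Each carbon therefore maps onto a CO2H group and onto a primary radical with no fast cyclisation path (a pent-4-enyl-type radical and a δ-keto radical), which allows a Ni-electrocatalytic doubly decarboxylative cross-coupling of acid 3 with keto acid 16.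
3. Acid 3 comes from a Z-selective Wittig reaction (C13=C14) of nonanal with the ω-carboxybutyl ylide; keto acid 16 comes from Weinreb amide 13 and the dianion of pent-4-ynoic acid, followed by alkyne hydrogenation.
4. Amide 13 comes from Noyori hydrogenation of β-keto ester 10 (sets C3), which is made from dihydrocaffeic acid 4 by silylation and Masamune homologation.
5. No ring is formed anywhere in the route; the catechol ring is bought with 4.

Key step: step 8

Remark: TBS = tert-butyldimethylsilyl. In step 8 both redox-active esters are made and electrolysed in the same flask, and spent metal reagents are written as their chlorides after acidic work-up.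

**Step 1**
Reactants: 1 (4-carboxybutyl)triphenylphosphonium bromide; 2 nonanal
Product: 3 (5Z)-tetradec-5-enoic acid
Conditions: NaHMDS (2.2 equiv), THF, 0 °C; then 2, −78 °C → rt; aq. HCl work-up, acid–base extraction
Reagents that add atoms: none
Why: Wittig olefination with a non-stabilised, lithium-free carboxylate ylide proceeds under kinetic control through the cis-oxaphosphetane, so the alkene that becomes C13=C14 should form Z-selectively.

**Step 2**
Reactants: 4 3-(3,4-dihydroxyphenyl)propanoic acid
Product: 6 3-[3,4-bis(tert-butyldimethylsilyloxy)phenyl]propanoic acid, via silyl ester 5 (not isolated)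
Conditions: TBSCl (3.5 equiv), imidazole, DMF, rt; then AcOH/THF/H2O, rt
Reagents that add atoms: tert-butyldimethylsilyl chloride (TBSCl), CC(C)(C)[Si](C)(C)Cl
Why: Exhaustive silylation (Corey conditions) followed by selective hydrolysis of the silyl ester, which is far more labile to mild aqueous acid than the two aryl silyl ethers.

**Step 3**
Reactants: 6 3-[3,4-bis(tert-butyldimethylsilyloxy)phenyl]propanoic acid; 7 potassium methyl malonate
Product: 10 methyl 5-[3,4-bis(tert-butyldimethylsilyloxy)phenyl]-3-oxopentanoate, via acyl imidazole 8 (not isolated), via acylmalonic half-ester 9 (not isolated)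
Conditions: CDI (1.1 equiv), THF, rt; then 7, MgCl2, Et3N, MeCN/THF, rt; cold 1 M HCl work-up
Reagents that add atoms: 1,1'-carbonyldiimidazole (CDI), O=C(n1ccnc1)n1ccnc1 (its imidazole unit is carried in intermediate 8 only)
Why: Masamune–Brooks homologation: the magnesium enolate of the malonate half-ester is C-acylated by the acyl imidazolide and the acylmalonate loses CO2, under near-neutral conditions that spare the aryl silyl ethers.

**Step 4**
Reactants: 10 methyl 5-[3,4-bis(tert-butyldimethylsilyloxy)phenyl]-3-oxopentanoate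
Product: 11 methyl (3S)-5-[3,4-bis(tert-butyldimethylsilyloxy)phenyl]-3-hydroxypentanoate
Conditions: H2 (4–10 atm), [RuCl2((S)-BINAP)]2·NEt3 (0.5 mol%), MeOH, 50 °C
Reagents that add atoms: none
Why: Noyori asymmetric hydrogenation of a β-keto ester: chelation of both carbonyls to the (S)-BINAP–Ru hydride fixes the face of hydride delivery, so the C3 carbinol should be set as S (mirror image of the (R)-BINAP/(R)-3-hydroxybutanoate paradigm) with the high enantioselectivity typical of this substrate class.

**Step 5**
Reactants: 11 methyl (3S)-5-[3,4-bis(tert-butyldimethylsilyloxy)phenyl]-3-hydroxypentanoate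
Product: 12 (3S)-5-[3,4-bis(tert-butyldimethylsilyloxy)phenyl]-3-hydroxy-N-methoxy-N-methylpentanamide
Conditions: MeNH(OMe)·HCl (3 equiv), i-PrMgCl (6.5 equiv), THF, −20 → 0 °C
Reagents that add atoms: N,O-dimethylhydroxylamine hydrochloride, CNOC.Cl
Why: Weinreb amide formation by aminolysis of the ester with the chloromagnesium amide; the β-hydroxyl is carried as its magnesium alkoxide and the stereocentre is not touched.

**Step 6**
Reactants: 12 (3S)-5-[3,4-bis(tert-butyldimethylsilyloxy)phenyl]-3-hydroxy-N-methoxy-N-methylpentanamide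
Product: 13 (3S)-5-[3,4-bis(tert-butyldimethylsilyloxy)phenyl]-3-(tert-butyldimethylsilyloxy)-N-methoxy-N-methylpentanamide
Conditions: TBSCl, imidazole, DMF, rt
Reagents that add atoms: tert-butyldimethylsilyl chloride (TBSCl), CC(C)(C)[Si](C)(C)Cl
Why: Standard silylation of the secondary alcohol blocks acylation during active-ester formation and retro-aldol or β-elimination later; this third TBS group leaves with the other two at the end.

**Step 7**
Reactants: 13 (3S)-5-[3,4-bis(tert-butyldimethylsilyloxy)phenyl]-3-(tert-butyldimethylsilyloxy)-N-methoxy-N-methylpentanamide; 14 pent-4-ynoic acid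
Product: 16 (8S)-10-[3,4-bis(tert-butyldimethylsilyloxy)phenyl]-8-(tert-butyldimethylsilyloxy)-6-oxodecanoic acid, via ynone acid 15 (not isolated)
Conditions: 14 (2.5 equiv), n-BuLi (5 equiv), THF/DMPU, −78 → −20 °C; add 13, → 0 °C; inverse quench into cold 1 M HCl; then H2 (1 atm), 10% Pd/C, EtOAc, rt
Reagents that add atoms: none
Why: Alkynyllithium addition to a Weinreb amide stops at the chelated tetrahedral intermediate and releases the ynone only on acidic quench (the inverse quench keeps the carboxyl protonated and should prevent conjugate lactonisation); Pd/C hydrogenation then saturates the alkyne to the four-methylene spacer while the fragment still holds no other reducible C=C bond.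

**Step 8**
Reactants: 3 (5Z)-tetradec-5-enoic acid; 16 (8S)-10-[3,4-bis(tert-butyldimethylsilyloxy)phenyl]-8-(tert-butyldimethylsilyloxy)-6-oxodecanoic acid
Product: 19 (3S,13Z)-1-[3,4-bis(tert-butyldimethylsilyloxy)phenyl]-3-(tert-butyldimethylsilyloxy)docos-13-en-5-one, via redox-active ester 17 (not isolated), via redox-active ester 18 (not isolated)
Conditions: 3 (3 equiv), 16 (1 equiv), N-hydroxyphthalimide, DIC, THF/DMF, rt; then NiCl2·6H2O (20 mol%), 2,2':6',2''-terpyridine (20 mol%), AgNO3 (30 mol%), NaI, DMF, Mg(+)/RVC(−), constant current (ca. 3 F/mol), rt, undivided cell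
Reagents that add atoms: N-hydroxyphthalimide, O=C1c2ccccc2C(=O)N1O (carried in intermediates 17 and 18 only)
Why: Each N-acyloxyphthalimide takes up one electron (from the silver-coated cathode or low-valent terpyridine–nickel), loses CO2 and phthalimide anion and gives a primary alkyl radical; the nickel centre captures the two radicals in turn and reductive elimination from the dialkylnickel species should forge the C9–C10 CH2–CH2 bond, the magnesium anode supplying the electrons. The closest known reaction type is the Ni-electrocatalytic doubly decarboxylative C(sp3)–C(sp3) cross-coupling of two primary alkyl redox-active esters formed in situ, the reductive counterpart of mixed Kolbe electrolysis. No ring is closed and no stereocentre is created; the C3 centre lies six bonds from the radical carbon and is not epimerisable under these conditions. Cross- over homo-coupling is only statistical for two like primary radicals, so it is secured by a threefold excess of the cheap acid 3, whose hydrocarbon homodimer and the hexasilylated diketone homodimer both differ widely in polarity from 19. Z-geometry and chain integrity should be kept because the radical from 17 is a pent-4-enyl radical (only 4-exo or 5-endo modes) and the radical from 18 is δ-keto (5-exo attack on C=O is reversible). The reductive regime leaves the dialkyl ketone, the isolated alkene and the electron-rich arene untouched, whereas anodic Kolbe conditions would oxidise the arene.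

**Step 9**
Reactants: 19 (3S,13Z)-1-[3,4-bis(tert-butyldimethylsilyloxy)phenyl]-3-(tert-butyldimethylsilyloxy)docos-13-en-5-one
Product: 20 (3S,13Z)-1-(3,4-dihydroxyphenyl)-3-hydroxydocos-13-en-5-one
Conditions: TBAF (5 equiv), AcOH (5 equiv), THF, 0 °C → rt, argon; aq. NH4Cl work-up
Reagents that add atoms: none
Why: Fluoride-induced cleavage of all three silyl ethers; acetic acid buffering keeps the medium non-basic so that the β-hydroxy ketone should neither dehydrate nor undergo retro-aldol cleavage, the catechol is not autoxidised and the isolated Z-alkene is inert.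

**Compound list**

1 | (4-carboxybutyl)triphenylphosphonium bromide | OC(=O)CCCC[P+](c1ccccc1)(c1ccccc1)c1ccccc1.[Br-] | starting material
2 | nonanal | CCCCCCCCC=O | starting material
3 | (5Z)-tetradec-5-enoic acid | CCCCCCCC/C=C\CCCC(=O)O | intermediate
4 | 3-(3,4-dihydroxyphenyl)propanoic acid | OC(=O)CCc1ccc(O)c(O)c1 | starting material
5 | tert-butyldimethylsilyl 3-[3,4-bis(tert-butyldimethylsilyloxy)phenyl]propanoate | CC(C)(C)[Si](C)(C)OC(=O)CCc1ccc(O[Si](C)(C)C(C)(C)C)c(O[Si](C)(C)C(C)(C)C)c1 | intermediate (not isolated)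
6 | 3-[3,4-bis(tert-butyldimethylsilyloxy)phenyl]propanoic acid | OC(=O)CCc1ccc(O[Si](C)(C)C(C)(C)C)c(O[Si](C)(C)C(C)(C)C)c1 | intermediate
7 | potassium methyl malonate | COC(=O)CC(=O)[O-].[K+] | starting material
8 | 1-{3-[3,4-bis(tert-butyldimethylsilyloxy)phenyl]propanoyl}imidazole | O=C(CCc1ccc(O[Si](C)(C)C(C)(C)C)c(O[Si](C)(C)C(C)(C)C)c1)n1ccnc1 | intermediate (not isolated)
9 | 5-[3,4-bis(tert-butyldimethylsilyloxy)phenyl]-2-(methoxycarbonyl)-3-oxopentanoic acid (present as its magnesium chelate) | COC(=O)C(C(=O)O)C(=O)CCc1ccc(O[Si](C)(C)C(C)(C)C)c(O[Si](C)(C)C(C)(C)C)c1 | intermediate (not isolated)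
10 | methyl 5-[3,4-bis(tert-butyldimethylsilyloxy)phenyl]-3-oxopentanoate | COC(=O)CC(=O)CCc1ccc(O[Si](C)(C)C(C)(C)C)c(O[Si](C)(C)C(C)(C)C)c1 | intermediate
11 | methyl (3S)-5-[3,4-bis(tert-butyldimethylsilyloxy)phenyl]-3-hydroxypentanoate | COC(=O)C[C@@H](O)CCc1ccc(O[Si](C)(C)C(C)(C)C)c(O[Si](C)(C)C(C)(C)C)c1 | intermediate
12 | (3S)-5-[3,4-bis(tert-butyldimethylsilyloxy)phenyl]-3-hydroxy-N-methoxy-N-methylpentanamide | CON(C)C(=O)C[C@@H](O)CCc1ccc(O[Si](C)(C)C(C)(C)C)c(O[Si](C)(C)C(C)(C)C)c1 | intermediate
13 | (3S)-5-[3,4-bis(tert-butyldimethylsilyloxy)phenyl]-3-(tert-butyldimethylsilyloxy)-N-methoxy-N-methylpentanamide | CON(C)C(=O)C[C@@H](O[Si](C)(C)C(C)(C)C)CCc1ccc(O[Si](C)(C)C(C)(C)C)c(O[Si](C)(C)C(C)(C)C)c1 | intermediate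
14 | pent-4-ynoic acid | C#CCCC(=O)O | starting material
15 | (8S)-10-[3,4-bis(tert-butyldimethylsilyloxy)phenyl]-8-(tert-butyldimethylsilyloxy)-6-oxodec-4-ynoic acid | OC(=O)CCC#CC(=O)C[C@@H](O[Si](C)(C)C(C)(C)C)CCc1ccc(O[Si](C)(C)C(C)(C)C)c(O[Si](C)(C)C(C)(C)C)c1 | intermediate (not isolated)
16 | (8S)-10-[3,4-bis(tert-butyldimethylsilyloxy)phenyl]-8-(tert-butyldimethylsilyloxy)-6-oxodecanoic acid | OC(=O)CCCCC(=O)C[C@@H](O[Si](C)(C)C(C)(C)C)CCc1ccc(O[Si](C)(C)C(C)(C)C)c(O[Si](C)(C)C(C)(C)C)c1 | intermediate
17 | 1,3-dioxoisoindolin-2-yl (5Z)-tetradec-5-enoate | CCCCCCCC/C=C\CCCC(=O)ON1C(=O)c2ccccc2C1=O | intermediate (not isolated)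
18 | 1,3-dioxoisoindolin-2-yl (8S)-10-[3,4-bis(tert-butyldimethylsilyloxy)phenyl]-8-(tert-butyldimethylsilyloxy)-6-oxodecanoate | O=C(CCCCC(=O)C[C@@H](O[Si](C)(C)C(C)(C)C)CCc1ccc(O[Si](C)(C)C(C)(C)C)c(O[Si](C)(C)C(C)(C)C)c1)ON1C(=O)c2ccccc2C1=O | intermediate (not isolated)
19 | (3S,13Z)-1-[3,4-bis(tert-butyldimethylsilyloxy)phenyl]-3-(tert-butyldimethylsilyloxy)docos-13-en-5-one | CCCCCCCC/C=C\CCCCCCCC(=O)C[C@@H](O[Si](C)(C)C(C)(C)C)CCc1ccc(O[Si](C)(C)C(C)(C)C)c(O[Si](C)(C)C(C)(C)C)c1 | intermediate
20 | (3S,13Z)-1-(3,4-dihydroxyphenyl)-3-hydroxydocos-13-en-5-one | CCCCCCCC/C=C\CCCCCCCC(=O)C[C@@H](O)CCc1ccc(O)c(O)c1 | target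

**Step count and risks**

Total step count: 9. Longest linear sequence: 8 steps (steps 2–9, from 4).

Steps most likely to fail:

- **Step 8.** Statistical homocoupling may outrun cross-coupling, the radical derived from 18 may be reduced to the alkane, and the aryl silyl ethers may be cleaved slowly by phthalimide anion in DMF. The fallback is a polarity-differentiated Ni-catalysed decarboxylative Negishi alkyl–alkyl coupling and sets out from 2 and 16. Nonanal 2 is olefinated with the ylide of commercial (4-hydroxybutyl)triphenylphosphonium bromide (NaHMDS, THF, −78 °C → rt) to give (4Z)-tridec-4-en-1-ol F1. This is converted with CBr4/PPh3 into (4Z)-1-bromotridec-4-ene F2, with Mg in THF into (4Z)-tridec-4-enylmagnesium bromide F3, and with ZnCl2 (0.5 equiv) into bis[(4Z)-tridec-4-enyl]zinc F4. Acid 16 is converted into ester 18, this time isolated (N-hydroxyphthalimide, DIC, CH2Cl2), and 18 is coupled with F4 (NiCl2·glyme, 4,4'-di-tert-butyl-2,2'-bipyridine, THF/DMF, rt). Only 18 then generates a radical, so homocoupling is suppressed; the fallback comes back to the route at 19.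

- **Step 7.** The dilithio species may be poorly soluble and add sluggishly, and the carboxylate may add in conjugate fashion to the ynone during the quench before hydrogenation. The fallback sets out from 13. Hex-5-enylmagnesium bromide (THF, 0 °C) should give (9S)-11-[3,4-bis(tert-butyldimethylsilyloxy)phenyl]-9-(tert-butyldimethylsilyloxy)undec-1-en-7-one F5. Ozonolysis (O3, CH2Cl2/MeOH, −78 °C, Sudan III end-point, then PPh3) should give (8S)-10-[3,4-bis(tert-butyldimethylsilyloxy)phenyl]-8-(tert-butyldimethylsilyloxy)-6-oxodecanal F6. Pinnick oxidation (NaClO2, NaH2PO4, 2-methylbut-2-ene, t-BuOH/H2O) comes back to the route at 16.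

- **Step 9.** Cleavage of the hindered secondary silyl ether may stay incomplete under buffered fluoride, base-induced dehydration or retro-aldol cleavage may set in once the buffer is consumed, and the catecholate may autoxidise. The fallback replaces the single global operation by two orthogonal unmasking operations and sets out from 19. Aqueous HF (48%) in MeCN at 0 °C should remove only the alkyl silyl ether and give (3S,13Z)-1-[3,4-bis(tert-butyldimethylsilyloxy)phenyl]-3-hydroxydocos-13-en-5-one F7. KHF2 in MeOH at rt, which is weakly acidic and selective for phenolic silyl ethers, then comes back to the route at 20.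

**Further compounds**

F1 | step 8 | (4Z)-tridec-4-en-1-ol | CCCCCCCC/C=C\CCCO
F2 | step 8 | (4Z)-1-bromotridec-4-ene | CCCCCCCC/C=C\CCCBr
F3 | step 8 | (4Z)-tridec-4-enylmagnesium bromide | CCCCCCCC/C=C\CCC[Mg]Br
F4 | step 8 | bis[(4Z)-tridec-4-enyl]zinc | CCCCCCCC/C=C\CCC[Zn]CCC/C=C\CCCCCCCC
F5 | step 7 | (9S)-11-[3,4-bis(tert-butyldimethylsilyloxy)phenyl]-9-(tert-butyldimethylsilyloxy)undec-1-en-7-one | C=CCCCCC(=O)C[C@@H](O[Si](C)(C)C(C)(C)C)CCc1ccc(O[Si](C)(C)C(C)(C)C)c(O[Si](C)(C)C(C)(C)C)c1
F6 | step 7 | (8S)-10-[3,4-bis(tert-butyldimethylsilyloxy)phenyl]-8-(tert-butyldimethylsilyloxy)-6-oxodecanal | O=CCCCCC(=O)C[C@@H](O[Si](C)(C)C(C)(C)C)CCc1ccc(O[Si](C)(C)C(C)(C)C)c(O[Si](C)(C)C(C)(C)C)c1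
F7 | step 9 | (3S,13Z)-1-[3,4-bis(tert-butyldimethylsilyloxy)phenyl]-3-hydroxydocos-13-en-5-one | CCCCCCCC/C=C\CCCCCCCC(=O)C[C@@H](O)CCc1ccc(O[Si](C)(C)C(C)(C)C)c(O[Si](C)(C)C(C)(C)C)c1
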